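Readings and results were computed with made-up constants; scatter was added.

The vessel was closed, stirred and held at one temperature, and the open question was whether its next charge, the beta run, deserved four times the Sub of the delta run.

| flask | Sub | Cat | time |
|---|---|---|---|
| delta | 0.0800 M | 0.00240 M |  |
| alpha | 0.120 M | 0.00240 M |  |
| epsilon | 0.0800 M | 0.00120 M |  |
| beta | 0.320 M | 0.00240 M | 3.2 h |

| run | time / h | [Prd] / M |
|---|---|---|
| delta run | 0.53 | 0.01063 |
| delta run | 1.1 | 0.02143 |
| delta run | 1.6 | 0.03005 |
| delta run | 2.1 | 0.03788 |
| delta run | 2.7 | 0.04435 |
| delta run | 3.2 | 0.04707 |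
| alpha run | 0.53 | 0.01109 |
| alpha run | 1.1 | 0.02230 |
| alpha run | 1.6 | 0.03152 |
| alpha run | 2.1 | 0.03990 |
| alpha run | 2.7 | 0.04814 |
| alpha run | 3.2 | 0.05268 |
| epsilon run | 0.53 | 0.00476 |
| epsilon run | 1.1 | 0.01067 |
| epsilon run | 1.6 | 0.01475 |
| epsilon run | 2.1 | 0.01999 |
| epsilon run | 2.7 | 0.02453 |
| epsilon run | 3.2 | 0.02812 |

(each reading ± 2 × 10⁻⁴ M)

- Overall: Sub -> Prd, with Cat as catalyst.
- Constant volume, constant temperature.
- A reading of a species includes what of it is bound.
- An order is taken over about fifteen percent of the charge, up and down.

- the exponent of [Sub] in the starting rate at the charge of the delta run (at the point where two percent of the Sub have become Prd) (one fixed amount of Prd, the same in the runs compared)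
- the exponent of [Cat] in the starting rate at the charge of the delta run (at the point where two percent of the Sub have become Prd)
- Prd in the beta run at 3.2 h, as a share of the Sub charged

I went at this by counting turnovers. In the delta run, 0.02143 M of Prd stood at 1.1 h over 0.00240 M of Cat, which gives 8.12 /h. This turn rate, the Prd made per Cat charged per hour (the turnover frequency), was the number I carried.

Could it be carried to beta? At that same time, read at equal time and not at equal Prd, the alpha run gave an order in Sub of 0.0981, and the epsilon run gave an order in Cat of 1.01. Both are readings with their scatter. So I let the turn rate stand for beta, which has the Cat of delta.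

Over 3.2 h that makes 26.0 turns, so c(Prd) comes to 0.0623 M, or 19.5% of the beta charge. But the alpha run had reached 21.9 turns by then, fewer than the count. My own estimate for beta therefore ran from 16.5% to 19.5%.

Even at the top of that band, my count gave 0.00966 M of Prd beyond the alpha run's reading for the 0.200 M of Sub beyond alpha's charge. That is poor pay where Sub is dear, so I decided to charge beta once, as a test of the count, and to leave its Cat unchanged.

The forecast stood at the top of my band, at 19.5%, and its range of 17% to 23% overlapped the band and reached above it, with orders 0.12 (0.03 to 0.24) in Sub and 1.07 (0.95 to 1.2) in Cat, on the ground that “the slowing follows Prd rather than time”.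

The flask gave 18.3% in the beta run, with orders 0.073 in Sub and 1.0 in Cat.

    Cat + Sub → Prd + Cat (1609 /M/h)
    2 Sub → J (4.968 /M/h)
    Cat + Sub ⇌ Cat.Sub, settled at all times (177.0 /M)

By the step that turns two Sub into J alone, the first half-life of the beta charge is 0.315 h, shorter than the 3.2 h of the run. In turns, the beta run made 24.4 against the count of 26.0. In the epsilon run, 8.12 /h on its 0.00120 M of Cat puts a quarter of the Sub charged at 2.05 h, and that run reached it at 2.13 h.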